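I was asked how much product this flask holds at 30 h, with what excess, and whether the exchange between the two substrates keeps pace.

| setting | south-east | flask |
|---|---|---|
| left-handed substrate | 0.30 M | 0.30 M |
| right-handed substrate | 0.30 M | 0.30 M |
| gas | 47 mM (held) | 47 mM (held) |
| racemization catalyst | 12 mol% | 12 mol% |
| remark | the very flask that is asked about, followed so far |  |
| time |  | 30 h |

south-east run (percent of the left-handed substrate and right-handed substrate together charged)

| time / h | left-handed product / % | right-handed product / % |
|---|---|---|
| 1.00 | 2.2 | 0 |
| 2.00 | 3.4 | 0.3 |
| 3.00 | 5.7 | 2.7 |
| 4.00 | 8.8 | 0 |
| 5.00 | 12.0 | 1.5 |

(readings scatter by 1 percentage point)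

- reagent is single-handed; left-handed substrate and right-handed substrate are mirror images of each other, charged as a racemate, each of them at the stated concentration
- at the start none of reagent is dissolved
- steps thought possible: reagent + left-handed substrate -> left-handed product; reagent + right-handed substrate -> right-handed product; left-handed substrate + racemization catalyst <-> right-handed substrate + racemization catalyst; gas <-> reagent; 2 racemization catalyst -> spent catalyst; 2 racemization catalyst <-> resting dimer
- an excess is below zero if the other one leads
- the handed part of reagent does not stay in what it makes, so the products of the two hands are mirror images too

- left-handed product and right-handed product together, in percent of the left-handed substrate and right-handed substrate charged together, at 30 h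
- excess of left-handed product over right-handed product in the product at 30 h
- whether the exchange between left-handed substrate and right-handed substrate keeps pace with the reaction: how far the product's excess at 30 h gets from its value without exchange to its value with instant exchange (above 80 % keeps pace, below 20 % hardly takes part, else lags behind)

The south-east run is this same flask followed for its first hours. Its summed readings put left-handed over right-handed product at a selectivity factor of 7.13. Its late slope gave the fast hand 0.0765 h⁻¹, as a reading, and I held that rate steady.

I then solved two extreme flasks. Without exchange, each hand reacts from its own charge, which gave a yield of 58.7 % and an excess of 53.2 %. With instant exchange, both substrates stay level, which gave a yield of 73.0 % and an excess of 75.4 %. A real exchange refills the left-handed substrate in part, so I expected this flask to lie between these two extreme flasks, whose excesses differ by 22 percentage points.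

The gap between the extremes is a count of turnovers. Instant exchange needs net crossings from right to left equal to half the surplus of left-handed product. That is yield times excess over loading, or 4.58 per catalyst charged, and I called it the turnover demand.

The forecast gave a yield of 66 %, an excess of 65 % and an exchange that lags behind, noting that “The five-hour data cannot show the racemization rate”.

The flask gave a yield of 65.1 % and an excess of 55.7 %, and its exchange lags behind, at 38 % of the way.

    reagent + left-handed substrate → left-handed product (k = 0.0590 M⁻¹ min⁻¹)
    reagent + right-handed substrate → right-handed product (k = 0.0100 M⁻¹ min⁻¹)
    left-handed substrate + racemization catalyst ⇌ right-handed substrate + racemization catalyst, rate k3*[racemization catalyst]*[left-handed substrate] forward; the back reaction follows from the equilibrium constant (k = 0.0630 M⁻¹ min⁻¹)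
    gas ⇌ reagent, rate k4*(csat - [reagent]) (kL = 0.00920 min⁻¹)
    2 racemization catalyst → spent catalyst (k = 0.0970 M⁻¹ min⁻¹)
    2 racemization catalyst ⇌ resting dimer (K = 54.0 M⁻¹, k = 0.0670 M⁻¹ min⁻¹)

From the hand balance at 30.0 h, this flask made 1.51 net turnovers per catalyst charged, against a demand of 4.58. The neighbouring flask, charged with 30 mol% of catalyst, had a demand of 1.83 by the same reckoning. It made 0.786 net turnovers per catalyst charged, and its excess reached 58.3 %.

(The data were generated by integration for substances that don't exist.)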